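**Retrosynthetic overview**

- The target, 15-acetoxylabda-7,13E-dien-17-oic acid, is traced back through C15 acetylation, alkene conjugation to C7=C8, trans-selective reduction of C5=C6 and aldehyde oxidation to a bicyclic 5,7-dien-17-al.
- Key disconnection: ring B is cut at C9–C10 and C7–C8, giving β-homocyclocitral (ring A with C6 and C7) and a side-chain enal (C17, C8, C9, C11–C16 with the C15 acetate).
- The strategy rests on ring B carrying the C7=C8 alkene conjugated to the C17 carbonyl on C8, next to the quaternary C10. This unsaturated carbonyl is what an aldehyde–aldehyde condensation leaves behind, and C10, having no hydrogen, allows only a cyclohexadienal.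
- The side-chain enal comes from geranyl acetate by 6,7-epoxidation, periodic acid cleavage and a two-carbon Wittig homologation.
- Ring order: ring A is purchased, ring B is closed in the key step (setting C9 and C10), and C5 is set afterwards by dissolving-metal reduction.

Key step: step 4

Remark on numbering: positions follow labdane numbering (ring A: C1–C5, C10; ring B: C5–C10; C17 on C8; side chain C11–C16; C20 on C10). β means the face of the C10 methyl group.

Assumption: the iminium ion of the diarylprolinol silyl ether is taken to react in its E geometry on the face away from the diphenyl(silyloxy)methyl group. On that model the R catalyst gives 9R.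

**Route**

Step 1
Reactants: 1 geranyl acetate
Product: 2 6,7-epoxygeranyl acetate (racemic at the epoxide carbon)
Conditions: mCPBA (1.05 equiv), NaHCO3, CH2Cl2, −10 to 0 °C
Reagents that add atoms: mCPBA, O=C(OO)c1cccc(Cl)c1
Why: Prilezhaev epoxidation is faster at the electron-rich distal trisubstituted alkene than at the 2,3-alkene, which is deactivated by the allylic acetoxy group; the new stereocentre is racemic and is removed in step 2.

Step 2
Reactants: 2 6,7-epoxygeranyl acetate
Product: 3 (4E)-6-acetoxy-4-methylhex-4-enal
Conditions: H5IO6 (1.2 equiv), THF–H2O, 0 °C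
Reagents that add atoms: none
Why: acid-promoted epoxide hydrolysis and Malaprade glycol cleavage in one operation should give the aldehyde and acetone, leaving the acetate and the E-trisubstituted alkene untouched.

Step 3
Reactants: 3 (4E)-6-acetoxy-4-methylhex-4-enal; 4 (triphenylphosphoranylidene)acetaldehyde
Product: 5 (2E,6E)-8-acetoxy-6-methylocta-2,6-dienal
Conditions: 4 (1.1 equiv), toluene, 80 °C
Reagents that add atoms: (triphenylphosphoranylidene)acetaldehyde (4), O=CC=P(c1ccccc1)(c1ccccc1)c1ccccc1
Why: Wittig olefination with a stabilised formylmethylene ylide is E-selective, and the conjugated product is less electrophilic than the saturated aldehyde, which limits a second homologation.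

Step 4
Reactants: 5 (2E,6E)-8-acetoxy-6-methylocta-2,6-dienal; 6 β-homocyclocitral (2.5 equiv)
Product: 10 15-acetoxylabda-5,7,13E-trien-17-al (9α-H; 10β-methyl), via dienamine 7 (not isolated), via iminium benzoate 8 (not isolated), via amino aldehyde cycloadduct 9 (not isolated)
Conditions: (R)-2-[diphenyl(trimethylsilyloxy)methyl]pyrrolidine (20 mol %), PhCO2H (20 mol %), toluene, 25 to 40 °C, slow addition of 5 to 6
Reagents that add atoms: none
Why: Proposed new method: the amine condenses with 6 to the 1-aminodiene 7 (N–C7=C6–C5=C10) and with 5 to the E-iminium ion 8; C10 of 7 adds to C9 of 8 in a vinylogous Michael step, the C8 enamine so formed attacks the C7 iminium carbon in a Mannich step, hydrolysis at C17 gives β-amino aldehyde 9, and E1cB loss of the amine from C7 gives the C7=C8 alkene of 10 and returns the catalyst. The closest known reaction type is the secondary-amine-catalysed condensation of two enals to cyclohexa-1,3-dienecarbaldehydes (dienamine Michael–Mannich or [4+2], then amine elimination), and thermal Diels–Alder reactions of 1-vinyl-2,6,6-trimethylcyclohexenes show that this fully substituted diene terminus can bond to an electron-poor alkene; what has not been shown is the amine-catalysed version at a tetrasubstituted γ-carbon. Ring B closes by a 6-(enolexo)-exo-trig Mannich cyclisation, so that overall the step is a formal [4+2] with the C7–C10 diene and the C8=C9 dienophile. C9 is set by the catalyst, whose diphenyl(silyloxy)methyl group covers one face of the E-iminium ion so that C10 arrives on the open face (9R with the R catalyst), and C10 is set relative to C9 by a compact endo-type arrangement with the iminium carbon under the diene and C11 pointing away, which places C11 cis to the C10 methyl. The step needs attack through C10 and not C6 and cross- and not self-condensation: adducts formed at C6 cannot close a six-membered ring and can revert while the C10 adduct is removed irreversibly by ring closure and elimination, C10 carries no hydrogen so only the cyclohexadienal can form, and 6, which is not conjugated, gives its dienamine faster than 5 and cannot act as acceptor, helped by slow addition of 5 to excess 6.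

Step 5
Reactants: 10 15-acetoxylabda-5,7,13E-trien-17-al
Product: 12 15-hydroxylabda-5,7,13E-trien-17-oic acid, via acetoxy dienoic acid 11 (not isolated)
Conditions: NaClO2, NaH2PO4, 2-methyl-2-butene, t-BuOH–H2O, 0 °C to rt; then LiOH·H2O, MeOH–H2O, rt; HCl (aq) to pH 3
Reagents that add atoms: sodium chlorite, [Na+].[O-]Cl=O
Why: Pinnick oxidation converts the hindered dienal to the acid with the hypochlorite scavenger protecting the C13=C14 alkene, and hydroxide then saponifies the primary acetate; C9–H is not acidic because its anion would be cross-conjugated, so C9 is not at risk.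

Step 6
Reactants: 12 15-hydroxylabda-5,7,13E-trien-17-oic acid
Product: 13 15-hydroxylabda-6,13E-dien-17-oic acid (5α-H, trans ring fusion; mixture of C8 epimers)
Conditions: Li (excess), NH3 (l)–THF, −78 °C; then solid NH4Cl; HCl (aq) to pH 3
Reagents that add atoms: none
Why: Birch-type dissolving-metal 1,6-reduction puts two electrons into the C5=C6–C7=C8–carboxylate system and ammonia protonates C5 axially on the α face, anti to the axial C10 methyl, as in metal–ammonia reductions of ring-fused enones, which sets the trans fusion; the dienediolate left behind resists further reduction and is protonated at C8 on quench, the carboxylate and alkoxide forms shield the acid and the allylic C15–O bond, and any conjugated C7=C8 acid formed directly converges with the main product at 16.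

Step 7
Reactants: 13 15-hydroxylabda-6,13E-dien-17-oic acid
Product: 14 methyl 15-hydroxylabda-6,13E-dien-17-oate (C8 epimers)
Conditions: TMSCHN2 (1.2 equiv), toluene–MeOH 3:1, 0 °C
Reagents that add atoms: trimethylsilyldiazomethane, C[Si](C)(C)C=[N+]=[N-]
Why: O-methylation of the carboxylic acid by the diazoalkane is selective over the primary alcohol and gives the ester needed for mild base isomerisation.

Step 8
Reactants: 14 methyl 15-hydroxylabda-6,13E-dien-17-oate
Product: 16 15-hydroxylabda-7,13E-dien-17-oic acid, via conjugated methyl ester 15 (not isolated)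
Conditions: NaOMe (0.5 equiv), MeOH, 65 °C; then KOH (aq), 70 °C; HCl (aq) to pH 3
Reagents that add atoms: potassium hydroxide, [K+].[OH-]
Why: base-mediated alkene isomerisation through the ester dienolate (deprotonation at C8, protonation at C6) should move the alkene into conjugation as the more stable trisubstituted C7=C8 enoate, removing the C8 centre without touching the non-acidic C9–H, and saponification follows in the same flask.

Step 9
Reactants: 16 15-hydroxylabda-7,13E-dien-17-oic acid
Product: 17 15-acetoxylabda-7,13E-dien-17-oic acid (target)
Conditions: Ac2O (2.5 equiv), pyridine, DMAP (5 mol %), CH2Cl2, 0 °C to rt; then THF–H2O, NaHCO3; acidify to pH 3–4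
Reagents that add atoms: acetic anhydride, CC(=O)OC(C)=O
Why: DMAP-catalysed acylation acetylates the primary allylic alcohol, and any mixed anhydride formed at the hindered C17 acid is hydrolysed back during the aqueous bicarbonate stir.

**Compound list**

1 | geranyl acetate, (2E)-3,7-dimethylocta-2,6-dien-1-yl acetate | CC(C)=CCC/C(C)=C/COC(C)=O | starting material
2 | 6,7-epoxygeranyl acetate, (2E)-5-(3,3-dimethyloxiran-2-yl)-3-methylpent-2-en-1-yl acetate (racemic) | CC1(C)OC1CC/C(C)=C/COC(C)=O | intermediate
3 | (4E)-6-acetoxy-4-methylhex-4-enal | O=CCC/C(C)=C/COC(C)=O | intermediate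
4 | (triphenylphosphoranylidene)acetaldehyde | O=CC=P(c1ccccc1)(c1ccccc1)c1ccccc1 | starting material
5 | (2E,6E)-8-acetoxy-6-methylocta-2,6-dienal | CC(=O)OC/C=C(\C)CC/C=C/C=O | intermediate
6 | β-homocyclocitral, 2-(2,6,6-trimethylcyclohex-1-en-1-yl)acetaldehyde | CC1=C(CC=O)C(C)(C)CCC1 | starting material
7 | dienamine of 6 with the R catalyst, (R)-2-[diphenyl(trimethylsilyloxy)methyl]-1-[(E)-2-(2,6,6-trimethylcyclohex-1-en-1-yl)ethenyl]pyrrolidine | CC1=C(/C=C/N2CCC[C@@H]2C(c3ccccc3)(c4ccccc4)O[Si](C)(C)C)C(C)(C)CCC1 | intermediate
8 | iminium benzoate of 5 with the R catalyst (E at C=N, s-trans) | CC(=O)OC/C=C(\C)CC/C=C/C=[N+]1\CCC[C@@H]1C(c2ccccc2)(c3ccccc3)O[Si](C)(C)C.[O-]C(=O)c1ccccc1 | intermediate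
9 | amino aldehyde cycloadduct, 15-acetoxy-7-[(R)-2-[diphenyl(trimethylsilyloxy)methyl]pyrrolidin-1-yl]labda-5,13E-dien-17-al (9α-H, 10β-methyl; C7 and C8 transient and left open) | CC(=O)OC/C=C(\C)CC[C@H]1C(C=O)C(N3CCC[C@@H]3C(c4ccccc4)(c5ccccc5)O[Si](C)(C)C)C=C2C(C)(C)CCC[C@]12C | intermediate
10 | 15-acetoxylabda-5,7,13E-trien-17-al (9R,10R; 9α-H, 10β-methyl) | CC(=O)OC/C=C(\C)CC[C@H]1C(C=O)=CC=C2C(C)(C)CCC[C@]12C | intermediate
11 | 15-acetoxylabda-5,7,13E-trien-17-oic acid | CC(=O)OC/C=C(\C)CC[C@H]1C(C(=O)O)=CC=C2C(C)(C)CCC[C@]12C | intermediate
12 | 15-hydroxylabda-5,7,13E-trien-17-oic acid | OC/C=C(\C)CC[C@H]1C(C(=O)O)=CC=C2C(C)(C)CCC[C@]12C | intermediate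
13 | 15-hydroxylabda-6,13E-dien-17-oic acid (5α-H, 9α-H, 10β-methyl; C8 epimers) | OC/C=C(\C)CC[C@H]1C(C(=O)O)C=C[C@H]2C(C)(C)CCC[C@]12C | intermediate
14 | methyl 15-hydroxylabda-6,13E-dien-17-oate (C8 epimers) | OC/C=C(\C)CC[C@H]1C(C(=O)OC)C=C[C@H]2C(C)(C)CCC[C@]12C | intermediate
15 | methyl 15-hydroxylabda-7,13E-dien-17-oate | OC/C=C(\C)CC[C@H]1C(C(=O)OC)=CC[C@H]2C(C)(C)CCC[C@]12C | intermediate
16 | 15-hydroxylabda-7,13E-dien-17-oic acid | OC/C=C(\C)CC[C@H]1C(C(=O)O)=CC[C@H]2C(C)(C)CCC[C@]12C | intermediate
17 | 15-acetoxylabda-7,13E-dien-17-oic acid, (1R,4aS,8aS)-1-[(3E)-5-acetoxy-3-methylpent-3-en-1-yl]-5,5,8a-trimethyl-1,4,4a,5,6,7,8,8a-octahydronaphthalene-2-carboxylic acid | CC(=O)OC/C=C(\C)CC[C@H]1C(C(=O)O)=CC[C@H]2C(C)(C)CCC[C@]12C | target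

**Step count**

Total steps: 9. Longest linear sequence: 9 steps (geranyl acetate 1 to target 17).

**Steps most likely to fail**

Risk 1, step 4 (key step, proposed new method). Bond formation at the fully substituted C10 may be too slow to compete with attack through C6 or with self-condensation of the enal, and face control could be eroded because both partners carry the chiral amine. The fallback replaces amine catalysis by a Lewis-acid Diels–Alder reaction of a preformed oxygenated diene. It sets out from 6, which with TBSOTf and Et3N in CH2Cl2 should give the silyl dienol ether (E)-tert-butyldimethyl{[2-(2,6,6-trimethylcyclohex-1-en-1-yl)ethenyl]oxy}silane F1. A chiral oxazaborolidinium triflimide (from diphenylprolinol, o-tolylboroxine and Tf2NH), in the enantiomer that exposes the required face of C9, would then catalyse the endo cycloaddition of this diene with enal 5 in CH2Cl2 at −78 to −40 °C. The expected product is the 7-silyloxy aldehyde 15-acetoxy-7-(tert-butyldimethylsilyloxy)labda-5,13E-dien-17-al F2, with the same C9–C10 and C7–C8 bonds and the regiochemistry of a 1-oxygenated diene. Acid-promoted loss of the silanol (TFA, CH2Cl2) would return the route at dienal 10.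

Risk 2, step 6. Electron transfer may cleave the allylic C15–O bond, the first protonation may occur at C7 and not C5, or the ring fusion may not be set cleanly. The fallback uses a homogeneous single-electron reductant on the ester, with the proton donor present from the start, in place of a dissolving metal on the dianion. It sets out from 12, which with TMSCHN2 in toluene–MeOH gives methyl 15-hydroxylabda-5,7,13E-trien-17-oate F3. Reduction with SmI2 in THF–DMA with t-BuOH, conditions for conjugate reduction of unsaturated esters that leave allylic C–O bonds alone in the absence of zerovalent palladium, should give the 1,6-reduced ester and return the route at 14.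

Risk 3, step 3. The formylmethylene Wittig reaction may be sluggish, or may run on to a second homologation of the product enal. The fallback builds the enal by olefin cross-metathesis. It sets out from 3, which with Ph3P=CH2 (from Ph3PCH3Br and KHMDS, THF, −78 to 0 °C) gives (2E)-3-methylhepta-2,6-dien-1-yl acetate F4. Cross-metathesis of its terminal alkene with crotonaldehyde (second-generation Grubbs catalyst, CH2Cl2, 40 °C) should give the E-enal and return the route at 5; the trisubstituted alkene is expected to stay inert.

**Further compounds**

F1 | step 4 | (E)-tert-butyldimethyl{[2-(2,6,6-trimethylcyclohex-1-en-1-yl)ethenyl]oxy}silane | CC1=C(/C=C/O[Si](C)(C)C(C)(C)C)C(C)(C)CCC1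
F2 | step 4 | 15-acetoxy-7-(tert-butyldimethylsilyloxy)labda-5,13E-dien-17-al (9α-H, 10β-methyl; C7 and C8 left open) | CC(=O)OC/C=C(\C)CC[C@H]1C(C=O)C(O[Si](C)(C)C(C)(C)C)C=C2C(C)(C)CCC[C@]12C
F3 | step 6 | methyl 15-hydroxylabda-5,7,13E-trien-17-oate | OC/C=C(\C)CC[C@H]1C(C(=O)OC)=CC=C2C(C)(C)CCC[C@]12C
F4 | step 3 | (2E)-3-methylhepta-2,6-dien-1-yl acetate | CC(=O)OC/C=C(\C)CCC=C
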